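**Plan**

1. Retrosynthesis: the phenol O–CH3 bond is cut first (the methyl ether is the one protecting group carried). Then two C–C bonds of the non-phenolic ring, C1'–C2' and C5'–C6', are cut together, which splits that ring into an aryl ethynyl ether and 3,5-dibromo-2-pyrone (with CO2 as the lost bridge).
2. Enabling feature: in the dibromophenoxy ring C1' carries the ether oxygen and C2' and C4' carry bromine. The C2'–C5' segment with this 1,3-dibromo pattern is the C3–C6 diene of 3,5-dibromo-2-pyrone, and C1'/C6' are the two sp carbons of an ynol ether already attached to the oxygen of the phenolic ring.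
3. The ynol ether goes back through a 2-bromovinyl ether and a vinyl ether (O–vinyl bond) to 2,4-dibromo-6-methoxyphenol, and that to 2-bromo-6-methoxyphenol (C4–Br bond); the pyrone comes from coumalic acid.
4. Forward: the phenolic ring is bought intact and completed by one bromination. Its oxygen is vinylated and raised to the alkyne level without organolithium reagents. The second ring is then grown on that oxygen by cycloaddition and CO2 loss, and demethylation ends the route.
5. Stereochemistry: the target has no stereocentre, so nothing has to be set; the only stereogenic intermediates (a racemic dibromide and a racemic bridged lactone) are transient.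

Key step: step 6

Remark: the target is achiral (no stereocentre, freely rotating diaryl ether), so the given SMILES describes a single compound and no enantioselective step is needed.

**Route**

Step 1
Reactants: 1 2-bromo-6-methoxyphenol
Product: 2 2,4-dibromo-6-methoxyphenol
Conditions: NBS (1.0 equiv), MeCN, 0 °C → rt
Reagents that add atoms: N-bromosuccinimide, O=C1CCC(=O)N1Br
Why: Electrophilic aromatic bromination, in which the free hydroxyl is the strongest director and its only open ortho/para position is the para carbon, so one equivalent of NBS should place bromine at C4.

Step 2
Reactants: 2 2,4-dibromo-6-methoxyphenol; 3 2,4,6-trivinylcyclotriboroxane–pyridine complex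
Product: 4 1,5-dibromo-2-(ethenyloxy)-3-methoxybenzene
Conditions: 3 (0.7 equiv), Cu(OAc)2 (1 equiv), pyridine, CH2Cl2, dry air, rt
Reagents that add atoms: none
Why: Chan–Lam oxidative copper coupling of a phenol with a vinylboron reagent (the boroxine serving as a vinylboronic acid equivalent) is an established route to aryl vinyl ethers and should leave the C–Br bonds alone, since Cu(II)/pyridine at room temperature does not insert into aryl bromides.

Step 3
Reactants: 4 1,5-dibromo-2-(ethenyloxy)-3-methoxybenzene
Product: 6 1,5-dibromo-2-{[(Z)-2-bromoethenyl]oxy}-3-methoxybenzene, via 1,2-dibromoethyl ether 5 (not isolated)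
Conditions: Br2 (1.0 equiv), CH2Cl2, −78 °C; then DBU (1.2 equiv), −78 °C → rt
Reagents that add atoms: bromine, BrBr
Why: Bromine should add to the electron-rich vinyl ether double bond far faster than it substitutes the doubly brominated ring, and the α-bromo ether 5 should then lose HBr by amidine-promoted E2 elimination (the labile anomeric bromide leaves, the β-bromine stays), the classical bromination–dehydrobromination of vinyl ethers, with the Z isomer expected to predominate.

Step 4
Reactants: 6 1,5-dibromo-2-{[(Z)-2-bromoethenyl]oxy}-3-methoxybenzene
Product: 7 1,5-dibromo-2-(ethynyloxy)-3-methoxybenzene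
Conditions: KOt-Bu (1.3 equiv), THF, −40 → 0 °C; cold pH 7 buffer work-up; kept cold in PhMe and used at once
Reagents that add atoms: none
Why: Anti E2 dehydrobromination of a (Z)-2-bromovinyl ether, whose O–CH hydrogen lies trans to bromine, is the standard halovinyl-ether route to terminal ynol ethers, and an alkoxide base is chosen because it spares the aryl bromides that an alkyllithium would exchange.

Step 5
Reactants: 8 coumalic acid
Product: 9 3,5-dibromo-2H-pyran-2-one
Conditions: NBS (2.5 equiv), LiOAc, MeCN–H2O, rt
Reagents that add atoms: N-bromosuccinimide, O=C1CCC(=O)N1Br
Why: Hunsdiecker-type bromodecarboxylation at C5 together with electrophilic bromination at C3 is a known one-pot conversion of coumalic acid into this pyrone.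

Step 6
Reactants: 7 1,5-dibromo-2-(ethynyloxy)-3-methoxybenzene; 9 3,5-dibromo-2H-pyran-2-one
Product: 11 1,5-dibromo-2-(2,4-dibromophenoxy)-3-methoxybenzene, via bridged bicyclic lactone 10 (not isolated)
Conditions: 7 (1.5 equiv), PhMe, BHT (cat.), 80–100 °C, sealed tube
Reagents that add atoms: none
Why: Proposed new method: the electron-poor diene of 9 (C3=C4–C5=C6) should take up the oxygen-polarised alkyne of 7 in an asynchronous inverse-electron-demand [4+2] cycloaddition in which the terminal alkyne carbon (the nucleophilic end) bonds to pyrone C6 and the oxygen-bearing carbon to C3, giving bridged lactone 10, which should aromatise at once by irreversible retro-[4+2] loss of CO2. The closest known reactions are the cycloadditions of 3,5-dibromo-2-pyrone with enol ethers, which place the alkoxy carbon next to the C3 bridgehead, and the Diels–Alder/decarboxylation benzannulation of 2-pyrones with alkynes; an aryl ethynyl ether has not been shown as the 2π partner. The six-membered carbocycle closes by intermolecular [4+2] annulation (four carbons from 9, two from 7), with both ring bonds C1'–C2' and C5'–C6' formed in the cycloaddition and no separate cyclisation needed. No stereocentre survives, because the two bridgehead centres of racemic 10 disappear when CO2 leaves. The step needs one regiochemical sense (2,4- and not 3,5-dibromophenoxy), which the match between the nucleophilic CH terminus of the ynol ether and the electrophilic C6 of the pyrone should secure. No metal or base is present, so the four aryl–bromine bonds and the methyl ether should stay untouched.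

Step 7
Reactants: 11 1,5-dibromo-2-(2,4-dibromophenoxy)-3-methoxybenzene
Product: 13 3,5-dibromo-2-(2,4-dibromophenoxy)phenol, via aryloxydibromoborane 12 (not isolated)
Conditions: BBr3 (3 equiv), CH2Cl2, −78 °C → rt; then H2O
Reagents that add atoms: none
Why: Boron tribromide demethylation of an aryl methyl ether, in which coordination at the methoxy oxygen and SN2 attack of bromide on the methyl carbon give aryloxyborane 12 and water then frees the phenol, while the diaryl ether (both carbons sp2) and the C–Br bonds are inert to the reagent.

**Compound list**

1 | 2-bromo-6-methoxyphenol | COc1cccc(Br)c1O | starting material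
2 | 2,4-dibromo-6-methoxyphenol | COc1cc(Br)cc(Br)c1O | intermediate
3 | 2,4,6-trivinylcyclotriboroxane–pyridine complex (1:1) | C=CB1OB(C=C)OB(C=C)O1.c1ccncc1 | starting material
4 | 1,5-dibromo-2-(ethenyloxy)-3-methoxybenzene | COc1cc(Br)cc(Br)c1OC=C | intermediate
5 | 1,5-dibromo-2-(1,2-dibromoethoxy)-3-methoxybenzene (racemic) | COc1cc(Br)cc(Br)c1OC(Br)CBr | intermediate
6 | 1,5-dibromo-2-{[(Z)-2-bromoethenyl]oxy}-3-methoxybenzene | COc1cc(Br)cc(Br)c1O/C=C\Br | intermediate
7 | 1,5-dibromo-2-(ethynyloxy)-3-methoxybenzene | COc1cc(Br)cc(Br)c1OC#C | intermediate
8 | coumalic acid (2-oxo-2H-pyran-5-carboxylic acid) | O=C(O)c1ccc(=O)oc1 | starting material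
9 | 3,5-dibromo-2H-pyran-2-one | O=c1occ(Br)cc1Br | intermediate
10 | 4,7-dibromo-5-(2,4-dibromo-6-methoxyphenoxy)-2-oxabicyclo[2.2.2]octa-5,7-dien-3-one (racemic; relative configuration of the bridgeheads fixed by the bicycle) | O=C1OC2C=C(Oc3c(OC)cc(Br)cc3Br)C1(Br)C=C2Br | intermediate
11 | 1,5-dibromo-2-(2,4-dibromophenoxy)-3-methoxybenzene | COc1cc(Br)cc(Br)c1Oc1ccc(Br)cc1Br | intermediate
12 | dibromo[3,5-dibromo-2-(2,4-dibromophenoxy)phenoxy]borane | BrB(Br)Oc1cc(Br)cc(Br)c1Oc1ccc(Br)cc1Br | intermediate
13 | 3,5-dibromo-2-(2,4-dibromophenoxy)phenol | Oc1cc(Br)cc(Br)c1Oc1ccc(Br)cc1Br | target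

**Count**

Total steps: 7. Longest linear sequence: 6 (steps 1–4, 6 and 7; step 5 supplies the second partner).

**Steps most likely to fail**

Step 6. Oligomerisation or adventitious hydration of the ynol ether may outrun the cycloaddition, or the cycloaddition may proceed with the reverse orientation. The fallback is a known, metal-free O-arylation by ligand coupling on iodine(III). It sets out from 2 and returns at 11. Phenol 2 would be treated with bis(2,4-dibromophenyl)iodonium chloride F1 in aqueous NaOH/dioxane at 80 °C. F1 is the symmetrical salt obtained from 1,3-dibromobenzene and iodyl sulfate in sulfuric acid, precipitated with chloride. Because both aryl groups on iodine are the same, only the 2,4-dibromophenyl group can be transferred, and no C–Br bond is activated.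

Step 4. The terminal ynol ether may be lost to base-promoted polymerisation or hydration during elimination, work-up and concentration, and any E-configured bromovinyl ether may eliminate only slowly. The fallback protects the alkyne terminus so that a stable compound is purified and stored. It sets out from 6 and returns at 7. Compound 6 would be treated with LiHMDS (2.2 equiv) in THF at −78 → −20 °C, so that elimination and deprotonation give lithium (2,4-dibromo-6-methoxyphenoxy)ethynide F2. This would be silylated in the flask with chlorotrimethylsilane to [(2,4-dibromo-6-methoxyphenoxy)ethynyl]trimethylsilane F3. After chromatography, F3 would be desilylated with acetic acid-buffered TBAF in THF at −40 °C directly before step 6, releasing 7 as a cold solution.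

Step 2. Transmetalation and C–O bond formation at a phenol oxygen flanked by bromine and methoxy may be sluggish, so that the vinylboron reagent is consumed by protodeboronation first. The fallback is a Williamson alkylation followed by E2 elimination. It sets out from 2 and returns at 4. Phenol 2 would be alkylated with excess 1,2-dibromoethane (K2CO3, MeCN, reflux) to 1,5-dibromo-2-(2-bromoethoxy)-3-methoxybenzene F4, which KOt-Bu in THF at rt should dehydrobrominate to vinyl ether 4.

**Further compounds**

F1 | step 6 | bis(2,4-dibromophenyl)iodonium chloride | Brc1ccc([I+]c2ccc(Br)cc2Br)c(Br)c1.[Cl-]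
F2 | step 4 | lithium (2,4-dibromo-6-methoxyphenoxy)ethynide | [Li]C#COc1c(OC)cc(Br)cc1Br
F3 | step 4 | [(2,4-dibromo-6-methoxyphenoxy)ethynyl]trimethylsilane | COc1cc(Br)cc(Br)c1OC#C[Si](C)(C)C
F4 | step 2 | 1,5-dibromo-2-(2-bromoethoxy)-3-methoxybenzene | COc1cc(Br)cc(Br)c1OCCBr
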